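Readings and results are simulated from invented constants.

What is left of X late in the zeta run still moves: cX goes from 13.6% at 2.00 min to 3.4% at 6.00 min, while D reads 72.5% and then 73.2%. The next charge is weighed here by how long X stands warm.

| flask | E | J | G | temperature | remark | time |
|---|---|---|---|---|---|---|
| theta | 24 mM | 1.1 equiv | 24 mM | 0 °C | run made earlier |  |
| zeta | 24 mM | 1.1 equiv | 12 mM | 11 °C | run made earlier |  |
| delta | 24 mM | 1.1 equiv | 18 mM | 0 °C | run made earlier |  |
| epsilon | 36 mM | 1.1 equiv | 24 mM | 11 °C | run made earlier |  |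
| dusk | 24 mM | 1.10 equiv | 24.0 mM |  | everything together at the start at −15 °C, warmed to 5 °C at 6.0 min | 10 min |
| summer | 24 mM | 1.10 equiv | 24.0 mM | 5 °C | everything together at the start | 10 min |
| midnight | 24 mM (fed, over 6.0 min) | 1.10 equiv | 24.0 mM | 5 °C | all else is in the flask from the start; the feed brings no volume worth counting | 10 min |
| winter | 24 mM | 1.10 equiv (fed, over 6.0 min) | 24.0 mM |  | the addition at −15 °C, then warmed to 5 °C; the feed brings no volume worth counting | 10 min |

- theta (time / min: X / %, D / %): 0.500: 15.4, 24.8; 0.833: 20.7, 34.9; 1.33: 22.9, 46.5; 2.00: 23.3, 55.0; 4.00: 21.2, 65.7; 6.00: 19.8, 68.5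
- zeta (time / min: X / %, D / %): 2.00: 13.6, 72.5; 4.00: 6.7, 72.8; 6.00: 3.4, 73.2; 8.00: 1.4, 73.6; 10.0: 1.2, 73.4; 12.0: 0.6, 72.4
- delta (time / min: X / %, D / %): 1.00: 21.9, 38.5; 1.50: 23.2, 48.8; 2.50: 23.7, 57.7; 4.00: 21.7, 66.5; 8.00: 16.5, 68.9; 12.0: 11.8, 70.1
- epsilon (time / min: X / %, D / %): 1.00: 23.2, 59.7; 3.00: 12.1, 65.3; 6.00: 4.9, 65.4; 8.00: 2.6, 64.9; 12.0: 0.8, 65.5

(standard deviation of a reading: 0.5 percentage points)

- what was read earlier has a scatter of 0.5 percentage points, one standard deviation

1. the flask that comes out highest in share of X in X plus D, or "all alike" when all lie within 1.5 percentage points (dusk / summer / midnight / winter / all alike)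
2. share of X in X plus D at the end, dusk
3. share of X in X plus D at the end, summer
4. share of X in X plus D at the end, midnight
5. share of X in X plus D at the end, winter

In logarithms that fall becomes a count of powers of ten. Zeta reads 0.151 min⁻¹. Delta, from 16.5% at 8.00 min to 11.8% at 12.0 min, reads 0.0364 min⁻¹, a rough reading, with D there still moving from 68.9% to 70.1%. The two runs also differ in G, 12 mM against 18 mM, but a straight line in the logarithm through both temperatures gives an estimate of 0.0694 min⁻¹ at 5 °C: the decade rate, the powers of ten by which cX falls per minute once its formation has stopped, a first-order constant on the base-ten scale.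

The reckoning here starts the fall from the theta peak reading, 23.3% at 2.00 min. Summer is then reckoned to lose 0.555 decades, which would leave cX near 6.49%. With D interpolated to 71.1%, the share of X, the selectivity, comes to 8.36%. Dusk spends 6.0 min at a decade rate extrapolated to 0.00525 min⁻¹ and the remainder at 5 °C, so it is reckoned to lose 0.309 decades, fewer than summer. Winter passes through the same cold stretch, but its J is fed slowly. On this count of decades, the decision is to charge dusk, with J present from the start.

The forecast, built on “X is lost after forming, while D stays flat”, names dusk and gives 22% for dusk, 17% for summer, 17% for midnight and 19% for winter.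

The flask gives dusk as highest, with 20.9% for dusk, 7.96% for summer, 9.04% for midnight and 10.6% for winter; the summer reckoning of 8.36% lies close to its result.

    E + J → X (k = 31.0 M⁻¹ min⁻¹, Ea = 55.0 kJ mol⁻¹)
    E + J → D, rate k2*[E] as long as [J] is above zero (k = 1.10 min⁻¹, Ea = 69.0 kJ mol⁻¹)
    J + G → L (k = 3.30 M⁻¹ min⁻¹, Ea = 40.0 kJ mol⁻¹)
    X → Q (k = 0.150 min⁻¹, Ea = 87.0 kJ mol⁻¹)
    2 E → Z (k = 1.60 M⁻¹ min⁻¹, Ea = 67.0 kJ mol⁻¹)
    (constants at 5 °C)

Summer has not come to rest at 10.0 min: cX still stands at 6.19%, and the further 90.0 min are worth 6.25 decades. The computed flask at 100 min shows X at 0%, Q up from 19.9% to 26.1% and D at 71.6%, so the share falls to 0%; dusk falls to 0%. For the repeat of summer at 20 °C, the same line, extrapolated, gives 0.481 min⁻¹, hence an estimate of 3.85 decades and cX near 0.00329%. That neighbour computes to a share of 0%, with Q at 21.3%.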